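In blue, the flask you are deciding on, the amount of target stops moving: from 72.0 h on it reads 13.5 %, 13.3 % and 13.8 % of the charge, a spread of 0.5 percentage points against a scatter of 0.5 points. So nothing is gained by waiting, and the decision is what to do at 5.0 d.

all flasks: starting material 20 mM
- blue: protic impurity 0.40 mM; temperature 60 °C; the very flask that is asked about, followed so far
- green: protic impurity 0.80 mM; temperature 66 °C; run made earlier
- flask: protic impurity 0.400 mM; temperature 60 °C; time 5.0 d

- blue (time / h: target / %): 6.00: 40.2; 20.0: 22.6; 30.0: 17.5; 48.0: 14.4; 72.0: 13.5; 96.0: 13.3; 120: 13.8
- green (time / h: target / %): 0.667: 24.8; 2.00: 42.0; 3.00: 39.6; 5.00: 32.0; 8.00: 24.2; 10.0: 20.9; 12.0: 19.1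

(each reading ± 0.5 percentage points)

- what is taken out of target is counted as made
- what was read earlier has a scatter of 0.5 percentage points, one standard deviation
- additions bring no volume worth counting

- target, in percent of the starting material first charged, at 5.0 d
- what to do for the largest gain in target; "none" if nothing gains more than 2 percentage points (alder / elm / maple / cedar / none)
- target present, with what was taken out counted in, in percent of the starting material first charged, after alder
- target present, with what was taken out counted in, in percent of the starting material first charged, after maple

- alder: change nothing and wait 10 d more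
- elm: at 5.0 d take out 90 % of the target then present, then wait 10 d
- maple: at 5.0 d raise the temperature by 10 K, then wait 10 d
- cedar: at 5.0 d add starting material, 50.0 % of the amount charged, then wait 10 d

I carry one quantity from these readings: the **settled share**, the fraction of what stands in the flask that rests as target once it stops moving (the equilibrium yield), 13.5 %. That is my answer for now. The excess over it fell with a half-life of about 9.00 h, as read between 6.00 h and 20.0 h. Since that is far shorter than the 10 d on offer, I assume any disturbance settles again.

Now go round once for elm. Taking out 90 % of the target removes 12.2 % of the charge, which leaves 87.8 % in the flask. The same share of that returns as 11.9 %, so the count reaches 24.1 %.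

| Option | Rule | Gain |
|---|---|---|
| alder | share unchanged | none |
| elm | taken out × (1 − share) | 11 points |
| cedar | added × share | 6.8 points |

Maple I cannot reckon, because green, at 66 °C, was still falling at 19.1 % when last read, so I leave the share at 13.5 % after heating. Elm beats cedar, so I would choose elm.

The forecast gives 13.5 % now, 13.5 % after alder, 14.5 % after maple and elm as the choice, with the ground “Removing target lets the pool re-equilibrate”.

    starting material → intermediate (k = 0.0279 min⁻¹, Ea = 106 kJ mol⁻¹)
    intermediate ⇌ target (K = 2.60, k = 0.00899 min⁻¹, Ea = 104 kJ mol⁻¹, ΔH = −11.0 kJ mol⁻¹)
    intermediate ⇌ isomer of the product (K = 15.0, k = 0.00530 min⁻¹, Ea = 104 kJ mol⁻¹, ΔH = −1.00 kJ mol⁻¹)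
    starting material + protic impurity → quenched substrate (k = 6.78 M⁻¹ min⁻¹, Ea = 51.0 kJ mol⁻¹)
    (constants at 60 °C)

The flask holds 13.7 % at 5.0 d; alder stays at 13.7 %, maple gives 12.5 %, and elm gains 11 points against 7 points for cedar. At 120 h the isomer of the product stands at 79.0 % of the charge, beside 5.27 % of intermediate. With 13.7 % as the share, the rules give 11 points for elm and 6.9 points for cedar. The flask kept at 45 °C holds, at the moment 120 h, 25.9 % of target, 65.1 % of isomer of the product, 6.94 % of intermediate and 2.00 % of quenched substrate.

All runs are calculated from invented constants.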